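The numbers in the tables were computed with constants of no real substance; noise was put on by code.

At early times none of X is in solution, so J can turn into Q while Z, which needs L from X, stays near zero.

common to all: J 0.20 M
- maple: X 0.27 M; run made earlier
- ash: X 2.2 M; run made earlier
- red: X 0.220 M; time 8.0 h
- green: X 0.550 M; time 8.0 h
- grey: X 1.40 M; time 8.0 h

| run | time / h | J / % | Z / % | Q / % |
|---|---|---|---|---|
| maple | 0.417 | 92.6 | 0 | 6.1 |
| maple | 1.33 | 79.1 | 0 | 19.2 |
| maple | 2.50 | 65.3 | 1.7 | 32.9 |
| maple | 3.00 | 60.2 | 2.6 | 36.4 |
| maple | 5.00 | 42.9 | 8.3 | 48.6 |
| maple | 6.00 | 35.4 | 12.2 | 51.6 |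
| maple | 8.00 | 26.7 | 18.9 | 53.6 |
| ash | 0.417 | 93.2 | 0.5 | 6.2 |
| ash | 1.33 | 80.6 | 0 | 19.9 |
| ash | 2.50 | 66.0 | 1.9 | 32.7 |
| ash | 3.00 | 60.5 | 2.9 | 36.6 |
| ash | 5.00 | 42.6 | 7.6 | 48.3 |
| ash | 6.00 | 36.2 | 11.9 | 51.0 |
| ash | 8.00 | 25.4 | 20.2 | 53.8 |

(each reading ± 0.5 percentage points)

- in percentages every species weighs as the J in it: one G counts as two
- for Z the G are counted in
- as a solid, counted per litre of solution: X
- candidate steps: L + Q -> Z; X <-> L; J + Z <-> G; J -> Q
- at the start none of X is in solution
- in an amount of Z, one G counts as one Z

- which of these there is most of at the end, counted by the J in it, red (Z / Q / J)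
- which of these there is most of at the end, counted by the J in it, green (Z / Q / J)
- which of these there is most of at the end, counted by the J in it, grey (Z / Q / J)
- final amount of the leader among these, as a percentage of the J charged, in red
- final amount of the leader among these, as a percentage of the J charged, in green
- final amount of the leader among these, as a percentage of the J charged, in grey

Maple and ash differ 8.15-fold in X, yet at 8.00 h they read Q 53.6 % and 53.8 %. What red, green and grey need to know is how much of their X the reaction takes. That is the claim on X: the share of the X charge that goes into the Z made by the asked time. It is the Z share times the J charge over the X charge. With the mean Z share of 19.6 %, red has 0.178, green 0.0711 and grey 0.0279. Maple stands at 0.145, so red lies just beyond what has been tried.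

One number is not quite enough, since the claim omits X standing in solution as L. In maple, Z gains 0.0671 /h per unit of Q between 3.00 h and 5.00 h and 0.0691 /h from there to 8.00 h. Within the scatter of these readings the two agree, which reads as a pseudo-first-order drain of Q over those hours. The size of L stays unread and red carries the largest claim, but my reckoning repeats the earlier runs: Q leads near 53.7 %.

The forecast gives Q in all three, at 54 %, 53.7 % and 53.7 %, adding: “Red is the only doubtful case”.

    L + Q → Z (k = 0.0337 /M/min)
    X ⇌ L, rate k2*(cs2 - [L]) while solid is left; crystals form when [L] > cs2 (solubility = 0.140 M, k = 0.00144 /min)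
    J + Z ⇌ G, settled at all times (K = 1.03 /M)
    J → Q (k = 0.00279 /min)

Red, green and grey each give Q ahead at 53.6 %. L stands at 0.0383 M in each at 8.00 h, below the saturation value of 0.14 M, while solid X stands at 64.7 % of its charge in red and 94.4 % in grey. In red, the claim plus L as a share of the X charge, 0.174, makes 35.2 %, and the solid missing is 35.3 % of the charge.

For one more flask, green with 0.80 M of J, the same Z share gives a claim of 0.284. That flask uses about half of that, 13.8 % of its X, with Z at 9.48 % and Q at 63.5 %.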